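**Retrosynthetic overview**
1. Target ⇐ global desilylation of a fully silylated acid; the acrylic acid comes from a primary allylic silyl ether (oxidation after the C5 hydroxyl is capped).
2. The C3 ester, the C4–alkenyl bond and the C5 carbinol ⇐ one tandem semipinacol (1,2-alkenyl shift) / Tishchenko coupling of a cis-2,3-epoxy cyclohexanol with the side-chain aldehyde (made from (S)-glycidol).
3. Epoxy alcohol ⇐ C5 enone ⇐ Wharton 1,3-transposition of the C3 enone.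
4. Key disconnection: cyclohexanone ⇐ one-carbon ring expansion (1,2-shift of the quaternary carbon in a β-oxido carbenoid) of a 2-ethenyl-2-methyl-3-alkenylcyclopentanone, itself from a three-component coupling on 2-methylcyclopent-2-enone.
5. Ring order: the only carbocycle is bought as a cyclopentenone and is enlarged to the cyclohexane in step 3; no other ring is formed.

Convention: ring carbons are called C1–C6 as in the target (C1 quaternary with methyl and ethenyl, C2 CH2, C3 ester carbinol, C4 bearing the acrylic acid, C5 free carbinol, C6 bearing the hydroxypropenyl group); TBS = tert-butyldimethylsilyl, TES = triethylsilyl.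
Assumption: the target can be isolated as the free γ-hydroxy acid (work-up at about pH 5) without lactonisation.

**Step 1**
Reactants: 1 2-bromoprop-2-en-1-ol
Product: 2 [(2-bromoprop-2-en-1-yl)oxy](tert-butyl)dimethylsilane
Conditions: TBSCl, imidazole, DMF, 0 → 23 °C
Reagents that add atoms: tert-butyldimethylsilyl chloride, CC(C)(C)[Si](C)(C)Cl
Why: Silyl ether formation on a primary alcohol is routine and the vinyl bromide is inert.

**Step 2**
Reactants: 2 [(2-bromoprop-2-en-1-yl)oxy](tert-butyl)dimethylsilane; 3 2-methylcyclopent-2-en-1-one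
Product: 6 (2R,3R)-2-ethenyl-2-methyl-3-{3-[(TBS)oxy]prop-1-en-2-yl}cyclopentan-1-one, via alkenylmagnesium bromide 4 (not isolated), via bromomagnesium enolate 5 (not isolated)
Conditions: 2, Mg, THF, 45 °C; then 3, Cu(OTf)2 (3 mol %), (4S,5S)-1,3-bis(2-methylbenzyl)-4,5-diphenylimidazolinium tetrafluoroborate (4 mol %), Et2O, −40 °C; then vinyl bromide (3 equiv), Pd2(dba)3 (2 mol %), P(t-Bu)3 (8 mol %), −40 → 20 °C
Reagents that add atoms: vinyl bromide, C=CBr
Why: Proposed new method: a copper–NHC-catalysed enantioselective 1,4-addition of the 1,1-disubstituted alkenyl Grignard reagent to the α-methyl enone sets C6 and leaves a regiodefined magnesium enolate, which is intercepted in the same flask by a vinylpalladium bromide (oxidative addition of vinyl bromide to zerovalent palladium, enolate transmetallation, C–C reductive elimination driven by the bulky P(t-Bu)3) on the face opposite the new C6 substituent, so the quaternary C1 forms with ethenyl trans and methyl cis to the alkenyl group; the closest known reactions are copper-catalysed asymmetric conjugate addition of alkyl Grignard reagents to 2-methylcycloalkenones with trapping of the magnesium enolate by carbon electrophiles, and palladium-catalysed α-vinylation of preformed ketone enolates with vinyl bromides, which have not been merged or run with an alkenyl nucleophile.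

**Step 3**
Reactants: 6 (2R,3R)-2-ethenyl-2-methyl-3-{3-[(TBS)oxy]prop-1-en-2-yl}cyclopentan-1-one
Product: 8 (3R,4S)-3-ethenyl-3-methyl-4-{3-[(TBS)oxy]prop-1-en-2-yl}cyclohexan-1-one, via lithium dibromomethyl carbinolate 7 (not isolated)
Conditions: CH2Br2, lithium 2,2,6,6-tetramethylpiperidide, THF, −78 °C; then n-BuLi, −78 → 0 °C; H2O
Reagents that add atoms: dibromomethane, BrCBr
Why: β-Oxido carbenoid ring expansion (one-carbon homologation by 1,2-shift): bromine–lithium exchange on the adduct gives a carbenoid in which the more substituted α-carbon (quaternary C1) migrates with retention, so the new CH2 (C2) is inserted between C1 and the carbonyl carbon (C3) and the C1/C6 configurations pass unchanged into the six-membered ring.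

**Step 4**
Reactants: 8 (3R,4S)-3-ethenyl-3-methyl-4-{3-[(TBS)oxy]prop-1-en-2-yl}cyclohexan-1-one
Product: 9 (4S,5R)-5-ethenyl-5-methyl-4-{3-[(TBS)oxy]prop-1-en-2-yl}cyclohex-2-en-1-one
Conditions: IBX (2.5 equiv), DMSO, 70 °C
Reagents that add atoms: none
Why: IBX dehydrogenation of a ketone to the enone can only run toward C4=C5 because C1 carries no hydrogen.

**Step 5**
Reactants: 9 (4S,5R)-5-ethenyl-5-methyl-4-{3-[(TBS)oxy]prop-1-en-2-yl}cyclohex-2-en-1-one
Product: 10 (1S,4R,5S,6S)-4-ethenyl-4-methyl-5-{3-[(TBS)oxy]prop-1-en-2-yl}-7-oxabicyclo[4.1.0]heptan-2-one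
Conditions: 30 % H2O2, NaOH (cat.), MeOH, 0 °C
Reagents that add atoms: hydrogen peroxide, OO
Why: Weitz–Scheffer nucleophilic epoxidation, with hydroperoxide adding to C5 anti to the neighbouring C6 substituent (the minor C5 epimer is harmless because C5 becomes a ketone in step 7).

**Step 6**
Reactants: 10 (1S,4R,5S,6S)-4-ethenyl-4-methyl-5-{3-[(TBS)oxy]prop-1-en-2-yl}-7-oxabicyclo[4.1.0]heptan-2-one
Product: 11 (1R,5R,6S)-5-ethenyl-5-methyl-6-{3-[(TBS)oxy]prop-1-en-2-yl}cyclohex-2-en-1-ol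
Conditions: N2H4·H2O, AcOH (cat.), MeOH, 0 → 23 °C, under argon
Reagents that add atoms: none
Why: Wharton transposition: the epoxy hydrazone fragments with loss of N2, moving the oxygen from C3 to C5 and the alkene to C3=C4.

**Step 7**
Reactants: 11 (1R,5R,6S)-5-ethenyl-5-methyl-6-{3-[(TBS)oxy]prop-1-en-2-yl}cyclohex-2-en-1-ol
Product: 12 (5R,6S)-5-ethenyl-5-methyl-6-{3-[(TBS)oxy]prop-1-en-2-yl}cyclohex-2-en-1-one
Conditions: Dess–Martin periodinane, CH2Cl2, 0 → 23 °C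
Reagents that add atoms: none
Why: Dess–Martin oxidation of the allylic alcohol gives the transposed enone under non-basic conditions, so the α-stereocentre C6 is not epimerised.

**Step 8**
Reactants: 1 2-bromoprop-2-en-1-ol
Product: 13 [(2-bromoprop-2-en-1-yl)oxy]triethylsilane
Conditions: TESCl, imidazole, CH2Cl2, 0 °C
Reagents that add atoms: chlorotriethylsilane, CC[Si](Cl)(CC)CC
Why: Silyl ether formation; the TES group is chosen so that this primary ether can later be oxidised selectively.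

**Step 9**
Reactants: 12 (5R,6S)-5-ethenyl-5-methyl-6-{3-[(TBS)oxy]prop-1-en-2-yl}cyclohex-2-en-1-one; 13 [(2-bromoprop-2-en-1-yl)oxy]triethylsilane
Product: 15 (1S,5R,6S)-5-ethenyl-5-methyl-6-{3-[(TBS)oxy]prop-1-en-2-yl}-1-{3-[(TES)oxy]prop-1-en-2-yl}cyclohex-2-en-1-ol, via alkenyllithium 14 (not isolated)
Conditions: 13, t-BuLi (2.0 equiv), Et2O, −78 °C; then 12, −78 °C; H2O
Reagents that add atoms: none
Why: 1,2-Addition of an alkenyllithium (from bromine–lithium exchange) to the enone carbonyl occurs from the face opposite the C6 substituent and the axial C1 methyl, placing the new alkenyl group trans and the tertiary OH cis to the C6 group.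

**Step 10**
Reactants: 15 (1S,5R,6S)-5-ethenyl-5-methyl-6-{3-[(TBS)oxy]prop-1-en-2-yl}-1-{3-[(TES)oxy]prop-1-en-2-yl}cyclohex-2-en-1-ol
Product: 16 (1S,2S,3S,4R,6S)-4-ethenyl-4-methyl-3-{3-[(TBS)oxy]prop-1-en-2-yl}-2-{3-[(TES)oxy]prop-1-en-2-yl}-7-oxabicyclo[4.1.0]heptan-2-ol
Conditions: VO(acac)2 (5 mol %), t-BuOOH (1.5 equiv, decane), CH2Cl2, 0 °C
Reagents that add atoms: tert-butyl hydroperoxide, CC(C)(C)OO
Why: Hydroxyl-directed vanadium-catalysed epoxidation delivers oxygen to the ring cis-alkene syn to the tertiary OH (the 1,1-disubstituted alkenes are slower and deactivated by their allylic silyloxy groups), giving the cis-epoxy alcohol with the C5 alkenyl group anti to the oxirane.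

**Step 11**
Reactants: 17 (S)-glycidol [(2S)-oxiran-2-ylmethanol]
Product: 18 (2R)-pent-4-ene-1,2-diol
Conditions: vinylmagnesium bromide (2.5 equiv), CuI (10 mol %), THF, −40 → 0 °C; H2O
Reagents that add atoms: vinylmagnesium bromide, C=C[Mg]Br
Why: Copper-catalysed epoxide opening at the unsubstituted carbon leaves the stereocentre untouched (the descriptor changes from S to R only through priorities).

**Step 12**
Reactants: 18 (2R)-pent-4-ene-1,2-diol
Product: 19 (4R)-4,5-bis[(TBS)oxy]pent-1-ene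
Conditions: TBSCl (2.4 equiv), imidazole, DMF, 23 °C
Reagents that add atoms: tert-butyldimethylsilyl chloride, CC(C)(C)[Si](C)(C)Cl
Why: Routine bis-silylation of a 1,2-diol.

**Step 13**
Reactants: 19 (4R)-4,5-bis[(TBS)oxy]pent-1-ene
Product: 21 (3R)-3,4-bis[(TBS)oxy]butanal, via ozonide 20 (not isolated)
Conditions: O3, CH2Cl2, −78 °C; then PPh3, −78 → 23 °C
Reagents that add atoms: ozone, [O-][O+]=O
Why: Ozonolysis with reductive work-up cleaves the terminal alkene to the aldehyde without touching the silyl ethers.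

**Step 14**
Reactants: 21 (3R)-3,4-bis[(TBS)oxy]butanal
Product: 22 (3R)-3,4-bis[(TBS)oxy]-2-methylidenebutanal
Conditions: 37 % aq. CH2O, pyrrolidine (10 mol %), propionic acid (10 mol %), i-PrOH, 45 °C
Reagents that add atoms: formaldehyde, C=O
Why: Organocatalytic α-methylenation (Mannich condensation then amine elimination) of the aldehyde; the stereocentre is not the enolised carbon.

**Step 15**
Reactants: 16 (1S,2S,3S,4R,6S)-4-ethenyl-4-methyl-3-{3-[(TBS)oxy]prop-1-en-2-yl}-2-{3-[(TES)oxy]prop-1-en-2-yl}-7-oxabicyclo[4.1.0]heptan-2-ol; 22 (3R)-3,4-bis[(TBS)oxy]-2-methylidenebutanal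
Product: 24 (1S,2S,3S,4S,5R)-5-ethenyl-3-hydroxy-5-methyl-4-{3-[(TBS)oxy]prop-1-en-2-yl}-2-{3-[(TES)oxy]prop-1-en-2-yl}cyclohexyl (3R)-3,4-bis[(TBS)oxy]-2-methylidenebutanoate, via samarium aldolate 23 (not isolated)
Conditions: SmI2 (0.3 equiv), 22 (3 equiv), THF, −10 → 20 °C
Reagents that add atoms: none
Why: Tandem semipinacol rearrangement/Evans–Tishchenko reduction: the trivalent samarium Lewis acid formed in situ opens the oxirane at C4 while the C5 alkenyl group, anti-periplanar to the breaking C4–O bond, makes a 1,2-shift with inversion at C4 (C4 group trans to C3–O), and the resulting C3 samarium alkoxide adds to aldehyde 22 and passes its hydride intramolecularly to the new C5 ketone, giving the 1,3-anti C5 alcohol and the C3 ester in one operation.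

**Step 16**
Reactants: 24 (the C5 alcohol from step 15)
Product: 25 (1S,2R,3S,4S,5R)-5-ethenyl-5-methyl-3-[(TES)oxy]-4-{3-[(TBS)oxy]prop-1-en-2-yl}-2-{3-[(TES)oxy]prop-1-en-2-yl}cyclohexyl (3R)-3,4-bis[(TBS)oxy]-2-methylidenebutanoate
Conditions: TESOTf, 2,6-lutidine, CH2Cl2, −78 °C
Reagents that add atoms: triethylsilyl trifluoromethanesulfonate, CC[Si](CC)(CC)OS(=O)(=O)C(F)(F)F
Why: Silyl triflate silylation of the hindered C5 alcohol blocks lactol and lactone formation during the next two oxidations.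

**Step 17**
Reactants: 25 (the C5 TES ether from step 16)
Product: 26 (1S,2R,3S,4S,5R)-5-ethenyl-5-methyl-2-(3-oxoprop-1-en-2-yl)-3-[(TES)oxy]-4-{3-[(TBS)oxy]prop-1-en-2-yl}cyclohexyl (3R)-3,4-bis[(TBS)oxy]-2-methylidenebutanoate
Conditions: (COCl)2, DMSO, CH2Cl2, −78 → −30 °C; then Et3N, −78 → 0 °C
Reagents that add atoms: none
Why: Swern conditions cleave and oxidise a primary TES ether directly to the aldehyde while the secondary TES ether and the TBS ethers survive.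

**Step 18**
Reactants: 26 (the enal from step 17)
Product: 27 2-[(1R,2S,3S,4R,6S)-6-{[(3R)-3,4-bis(TBS-oxy)-2-methylidenebutanoyl]oxy}-4-ethenyl-4-methyl-3-{3-[(TBS)oxy]prop-1-en-2-yl}-2-[(TES)oxy]cyclohexyl]prop-2-enoic acid
Conditions: NaClO2, NaH2PO4, 2-methylbut-2-ene, t-BuOH/H2O, 0 °C
Reagents that add atoms: sodium chlorite, [Na+].[O-]Cl=O
Why: Pinnick oxidation converts the 2-substituted acrolein to the acrylic acid without touching alkenes, esters or silyl ethers.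

**Step 19**
Reactants: 27 (the silylated acid from step 18)
Product: 28 2-[(1S,2S,3S,4R,6S)-6-{[(3R)-3,4-dihydroxy-2-methylidenebutanoyl]oxy}-4-ethenyl-2-hydroxy-3-(3-hydroxyprop-1-en-2-yl)-4-methylcyclohexyl]prop-2-enoic acid
Conditions: HF·pyridine, pyridine, THF, 0 → 23 °C; pH 5 buffer work-up
Reagents that add atoms: none
Why: Buffered fluoride desilylation removes the TES and three TBS groups under conditions that avoid both base (ester cleavage, acyl migration) and strong acid (lactonisation).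

**Compound list**
1 | 2-bromoprop-2-en-1-ol | C=C(Br)CO | starting material
2 | [(2-bromoprop-2-en-1-yl)oxy](tert-butyl)dimethylsilane | C=C(Br)CO[Si](C)(C)C(C)(C)C | intermediate
3 | 2-methylcyclopent-2-en-1-one | CC1=CCCC1=O | starting material
4 | {3-[(TBS)oxy]prop-1-en-2-yl}magnesium bromide | C=C([Mg]Br)CO[Si](C)(C)C(C)(C)C | intermediate (not isolated)
5 | bromomagnesium (3R)-2-methyl-3-{3-[(TBS)oxy]prop-1-en-2-yl}cyclopent-1-en-1-olate | CC1=C(O[Mg]Br)CC[C@@H]1C(=C)CO[Si](C)(C)C(C)(C)C | intermediate (not isolated)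
6 | (2R,3R)-2-ethenyl-2-methyl-3-{3-[(TBS)oxy]prop-1-en-2-yl}cyclopentan-1-one (ethenyl trans to the alkenyl group) | C=C[C@@]1(C)C(=O)CC[C@@H]1C(=C)CO[Si](C)(C)C(C)(C)C | intermediate
7 | lithium (2R,3R)-1-(dibromomethyl)-2-ethenyl-2-methyl-3-{3-[(TBS)oxy]prop-1-en-2-yl}cyclopentan-1-olate (both C1 epimers) | C=C[C@@]1(C)C(O[Li])(C(Br)Br)CC[C@@H]1C(=C)CO[Si](C)(C)C(C)(C)C | intermediate (not isolated)
8 | (3R,4S)-3-ethenyl-3-methyl-4-{3-[(TBS)oxy]prop-1-en-2-yl}cyclohexan-1-one | C=C[C@@]1(C)CC(=O)CC[C@@H]1C(=C)CO[Si](C)(C)C(C)(C)C | intermediate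
9 | (4S,5R)-5-ethenyl-5-methyl-4-{3-[(TBS)oxy]prop-1-en-2-yl}cyclohex-2-en-1-one | C=C[C@@]1(C)CC(=O)C=C[C@@H]1C(=C)CO[Si](C)(C)C(C)(C)C | intermediate
10 | (1S,4R,5S,6S)-4-ethenyl-4-methyl-5-{3-[(TBS)oxy]prop-1-en-2-yl}-7-oxabicyclo[4.1.0]heptan-2-one (oxirane anti to the alkenyl group) | C=C[C@@]1(C)CC(=O)[C@H]2O[C@H]2[C@@H]1C(=C)CO[Si](C)(C)C(C)(C)C | intermediate
11 | (1R,5R,6S)-5-ethenyl-5-methyl-6-{3-[(TBS)oxy]prop-1-en-2-yl}cyclohex-2-en-1-ol | C=C[C@@]1(C)CC=C[C@@H](O)[C@@H]1C(=C)CO[Si](C)(C)C(C)(C)C | intermediate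
12 | (5R,6S)-5-ethenyl-5-methyl-6-{3-[(TBS)oxy]prop-1-en-2-yl}cyclohex-2-en-1-one | C=C[C@@]1(C)CC=CC(=O)[C@@H]1C(=C)CO[Si](C)(C)C(C)(C)C | intermediate
13 | [(2-bromoprop-2-en-1-yl)oxy]triethylsilane | C=C(Br)CO[Si](CC)(CC)CC | intermediate
14 | {3-[(TES)oxy]prop-1-en-2-yl}lithium | C=C([Li])CO[Si](CC)(CC)CC | intermediate (not isolated)
15 | (1S,5R,6S)-5-ethenyl-5-methyl-6-{3-[(TBS)oxy]prop-1-en-2-yl}-1-{3-[(TES)oxy]prop-1-en-2-yl}cyclohex-2-en-1-ol (OH cis to the C6 alkenyl group) | C=C[C@@]1(C)CC=C[C@@](O)(C(=C)CO[Si](CC)(CC)CC)[C@@H]1C(=C)CO[Si](C)(C)C(C)(C)C | intermediate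
16 | (1S,2S,3S,4R,6S)-4-ethenyl-4-methyl-3-{3-[(TBS)oxy]prop-1-en-2-yl}-2-{3-[(TES)oxy]prop-1-en-2-yl}-7-oxabicyclo[4.1.0]heptan-2-ol (oxirane cis to OH) | C=C[C@@]1(C)C[C@@H]2O[C@@H]2[C@@](O)(C(=C)CO[Si](CC)(CC)CC)[C@@H]1C(=C)CO[Si](C)(C)C(C)(C)C | intermediate
17 | (S)-glycidol | OC[C@H]1CO1 | starting material
18 | (2R)-pent-4-ene-1,2-diol | C=CC[C@@H](O)CO | intermediate
19 | (4R)-4,5-bis[(TBS)oxy]pent-1-ene | C=CC[C@@H](O[Si](C)(C)C(C)(C)C)CO[Si](C)(C)C(C)(C)C | intermediate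
20 | 3-{(2R)-2,3-bis[(TBS)oxy]propyl}-1,2,4-trioxolane (both ring epimers) | C1OOC(C[C@@H](O[Si](C)(C)C(C)(C)C)CO[Si](C)(C)C(C)(C)C)O1 | intermediate (not isolated)
21 | (3R)-3,4-bis[(TBS)oxy]butanal | O=CC[C@@H](O[Si](C)(C)C(C)(C)C)CO[Si](C)(C)C(C)(C)C | intermediate
22 | (3R)-3,4-bis[(TBS)oxy]-2-methylidenebutanal | O=CC(=C)[C@@H](O[Si](C)(C)C(C)(C)C)CO[Si](C)(C)C(C)(C)C | intermediate
23 | (2S,3R,5S,6R)-3-ethenyl-5-hydroxy-3-methyl-2-{3-[(TBS)oxy]prop-1-en-2-yl}-6-{3-[(TES)oxy]prop-1-en-2-yl}cyclohexan-1-one (present as its samarium alkoxide) | C=C[C@@]1(C)C[C@H](O)[C@@H](C(=C)CO[Si](CC)(CC)CC)C(=O)[C@@H]1C(=C)CO[Si](C)(C)C(C)(C)C | intermediate (not isolated)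
24 | (1S,2S,3S,4S,5R)-5-ethenyl-3-hydroxy-5-methyl-4-{3-[(TBS)oxy]prop-1-en-2-yl}-2-{3-[(TES)oxy]prop-1-en-2-yl}cyclohexyl (3R)-3,4-bis[(TBS)oxy]-2-methylidenebutanoate | C=C[C@@]1(C)C[C@H](OC(=O)C(=C)[C@@H](O[Si](C)(C)C(C)(C)C)CO[Si](C)(C)C(C)(C)C)[C@@H](C(=C)CO[Si](CC)(CC)CC)[C@@H](O)[C@@H]1C(=C)CO[Si](C)(C)C(C)(C)C | intermediate
25 | (1S,2R,3S,4S,5R)-5-ethenyl-5-methyl-3-[(TES)oxy]-4-{3-[(TBS)oxy]prop-1-en-2-yl}-2-{3-[(TES)oxy]prop-1-en-2-yl}cyclohexyl (3R)-3,4-bis[(TBS)oxy]-2-methylidenebutanoate | C=C[C@@]1(C)C[C@H](OC(=O)C(=C)[C@@H](O[Si](C)(C)C(C)(C)C)CO[Si](C)(C)C(C)(C)C)[C@@H](C(=C)CO[Si](CC)(CC)CC)[C@@H](O[Si](CC)(CC)CC)[C@@H]1C(=C)CO[Si](C)(C)C(C)(C)C | intermediate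
26 | (1S,2R,3S,4S,5R)-5-ethenyl-5-methyl-2-(3-oxoprop-1-en-2-yl)-3-[(TES)oxy]-4-{3-[(TBS)oxy]prop-1-en-2-yl}cyclohexyl (3R)-3,4-bis[(TBS)oxy]-2-methylidenebutanoate | C=C[C@@]1(C)C[C@H](OC(=O)C(=C)[C@@H](O[Si](C)(C)C(C)(C)C)CO[Si](C)(C)C(C)(C)C)[C@@H](C(=C)C=O)[C@@H](O[Si](CC)(CC)CC)[C@@H]1C(=C)CO[Si](C)(C)C(C)(C)C | intermediate
27 | 2-[(1R,2S,3S,4R,6S)-6-{[(3R)-3,4-bis(TBS-oxy)-2-methylidenebutanoyl]oxy}-4-ethenyl-4-methyl-3-{3-[(TBS)oxy]prop-1-en-2-yl}-2-[(TES)oxy]cyclohexyl]prop-2-enoic acid | C=C[C@@]1(C)C[C@H](OC(=O)C(=C)[C@@H](O[Si](C)(C)C(C)(C)C)CO[Si](C)(C)C(C)(C)C)[C@@H](C(=C)C(=O)O)[C@@H](O[Si](CC)(CC)CC)[C@@H]1C(=C)CO[Si](C)(C)C(C)(C)C | intermediate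
28 | 2-[(1S,2S,3S,4R,6S)-6-{[(3R)-3,4-dihydroxy-2-methylidenebutanoyl]oxy}-4-ethenyl-2-hydroxy-3-(3-hydroxyprop-1-en-2-yl)-4-methylcyclohexyl]prop-2-enoic acid | C=C[C@@]1(C)C[C@H](OC(=O)C(=C)[C@@H](O)CO)[C@@H](C(=C)C(=O)O)[C@@H](O)[C@@H]1C(=C)CO | target

**Totals**
Total step count: 19. Longest linear sequence: 14 steps (steps 1, 2, 3, 4, 5, 6, 7, 9, 10, 15, 16, 17, 18, 19).

**The three steps most likely to fail**

Step 2 (the proposed new three-component coupling). The alkenyl Grignard may add with low enantioselectivity, or the magnesium enolate may not transfer to palladium. The fallback uses known, substrate-controlled chemistry; it sets out from bromide 2 and comes back at ketone 6. Commercial (R)-4-hydroxycyclopent-2-en-1-one is silylated (TBSCl, imidazole) to (R)-4-[(TBS)oxy]cyclopent-2-en-1-one F1. The lithium zincate made from 2 (t-BuLi, then Me2Zn) adds to F1 anti to the silyloxy group, and the enolate is methylated in the same flask with MeI/HMPA (the classical three-component coupling) to give (2R,3S,4R)-4-[(TBS)oxy]-2-methyl-3-{3-[(TBS)oxy]prop-1-en-2-yl}cyclopentan-1-one F2. DBU eliminates the silyloxy group to give (4S,5R)-5-methyl-4-{3-[(TBS)oxy]prop-1-en-2-yl}cyclopent-2-en-1-one F3. Its α'-lithium enolate (LiN(i-Pr)2, −78 °C) adds to phenyl vinyl sulfoxide anti to the alkenyl group to give (4R,5R)-5-methyl-5-[2-(phenylsulfinyl)ethyl]-4-{3-[(TBS)oxy]prop-1-en-2-yl}cyclopent-2-en-1-one F4, and thermal sulfoxide elimination (toluene, 110 °C) gives (4R,5R)-5-ethenyl-5-methyl-4-{3-[(TBS)oxy]prop-1-en-2-yl}cyclopent-2-en-1-one F5. Conjugate reduction with [(Ph3P)CuH]6 returns 6.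

Step 15 (tandem 1,2-alkenyl shift/Tishchenko coupling). The α-branched enal 22 may be a poor hydride donor, or the acyl group may migrate from the C3 to the C5 oxygen. The fallback separates the events; it sets out from epoxy alcohol 16 and aldehyde 22 and comes back at ester 24. ZnBr2 (CH2Cl2, 0 °C) effects the same stereospecific alkenyl shift, and β-hydroxy ketone 23 is isolated. Me4NBH(OAc)3 (AcOH/MeCN, −20 °C) gives by hydroxyl-directed reduction the 1,3-anti diol (1S,2R,3S,4S,5R)-5-ethenyl-5-methyl-4-{3-[(TBS)oxy]prop-1-en-2-yl}-2-{3-[(TES)oxy]prop-1-en-2-yl}cyclohexane-1,3-diol F9. Aldehyde 22 is oxidised (NaClO2, NaH2PO4, 2-methylbut-2-ene) to (3R)-3,4-bis[(TBS)oxy]-2-methylidenebutanoic acid F10. Yamaguchi esterification (2,4,6-trichlorobenzoyl chloride, Et3N, DMAP) of F9 with F10 should acylate the less hindered C3 hydroxyl (one branched neighbour) rather than the C5 hydroxyl (two alkenyl-bearing neighbours), giving 24.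

Step 10 (directed epoxidation). The alkenyl group on C5 is also allylic to the tertiary hydroxyl and may be epoxidised competitively. The fallback installs the oxirane before that alkene exists; it sets out from enone 12 and comes back at epoxy alcohol 16. Luche reduction (NaBH4, CeCl3·7H2O, MeOH, −78 °C) from the face opposite the C6 substituent gives (1S,5R,6S)-5-ethenyl-5-methyl-6-{3-[(TBS)oxy]prop-1-en-2-yl}cyclohex-2-en-1-ol F6. VO(acac)2/t-BuOOH epoxidation syn to the hydroxyl gives (1R,2R,3S,4R,6S)-4-ethenyl-4-methyl-3-{3-[(TBS)oxy]prop-1-en-2-yl}-7-oxabicyclo[4.1.0]heptan-2-ol F7. Dess–Martin oxidation gives (1S,3S,4R,6S)-4-ethenyl-4-methyl-3-{3-[(TBS)oxy]prop-1-en-2-yl}-7-oxabicyclo[4.1.0]heptan-2-one F8. Alkenyllithium 14 then adds anti to both the oxirane and the C6 group to give 16.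

**Further compounds**
F1 | step 2 | (R)-4-[(TBS)oxy]cyclopent-2-en-1-one | O=C1C=C[C@H](O[Si](C)(C)C(C)(C)C)C1
F2 | step 2 | (2R,3S,4R)-4-[(TBS)oxy]-2-methyl-3-{3-[(TBS)oxy]prop-1-en-2-yl}cyclopentan-1-one | C[C@H]1C(=O)C[C@@H](O[Si](C)(C)C(C)(C)C)[C@@H]1C(=C)CO[Si](C)(C)C(C)(C)C
F3 | step 2 | (4S,5R)-5-methyl-4-{3-[(TBS)oxy]prop-1-en-2-yl}cyclopent-2-en-1-one | C[C@H]1C(=O)C=C[C@@H]1C(=C)CO[Si](C)(C)C(C)(C)C
F4 | step 2 | (4R,5R)-5-methyl-5-[2-(phenylsulfinyl)ethyl]-4-{3-[(TBS)oxy]prop-1-en-2-yl}cyclopent-2-en-1-one (both sulfur epimers) | O=S(CC[C@@]1(C)C(=O)C=C[C@@H]1C(=C)CO[Si](C)(C)C(C)(C)C)c1ccccc1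
F5 | step 2 | (4R,5R)-5-ethenyl-5-methyl-4-{3-[(TBS)oxy]prop-1-en-2-yl}cyclopent-2-en-1-one | C=C[C@@]1(C)C(=O)C=C[C@@H]1C(=C)CO[Si](C)(C)C(C)(C)C
F6 | step 10 | (1S,5R,6S)-5-ethenyl-5-methyl-6-{3-[(TBS)oxy]prop-1-en-2-yl}cyclohex-2-en-1-ol | C=C[C@@]1(C)CC=C[C@H](O)[C@@H]1C(=C)CO[Si](C)(C)C(C)(C)C
F7 | step 10 | (1R,2R,3S,4R,6S)-4-ethenyl-4-methyl-3-{3-[(TBS)oxy]prop-1-en-2-yl}-7-oxabicyclo[4.1.0]heptan-2-ol | C=C[C@@]1(C)C[C@@H]2O[C@@H]2[C@H](O)[C@@H]1C(=C)CO[Si](C)(C)C(C)(C)C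
F8 | step 10 | (1S,3S,4R,6S)-4-ethenyl-4-methyl-3-{3-[(TBS)oxy]prop-1-en-2-yl}-7-oxabicyclo[4.1.0]heptan-2-one | C=C[C@@]1(C)C[C@@H]2O[C@@H]2C(=O)[C@@H]1C(=C)CO[Si](C)(C)C(C)(C)C
F9 | step 15 | (1S,2R,3S,4S,5R)-5-ethenyl-5-methyl-4-{3-[(TBS)oxy]prop-1-en-2-yl}-2-{3-[(TES)oxy]prop-1-en-2-yl}cyclohexane-1,3-diol | C=C[C@@]1(C)C[C@H](O)[C@@H](C(=C)CO[Si](CC)(CC)CC)[C@@H](O)[C@@H]1C(=C)CO[Si](C)(C)C(C)(C)C
F10 | step 15 | (3R)-3,4-bis[(TBS)oxy]-2-methylidenebutanoic acid | OC(=O)C(=C)[C@@H](O[Si](C)(C)C(C)(C)C)CO[Si](C)(C)C(C)(C)C
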